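Both isoprenoid units of the target are attached to carbon atoms that neighbour or face a phenolic oxygen: C8 of ring A lies para to O5, and the pyran ring bridges O4' and C5' of ring B. Each unit is therefore traced back to an ether on that oxygen, and a single heating of the (2S)-flavanone carrying a 5-O-prenyl ether, a 4'-O-(1,1-dimethylpropargyl) ether and a 2'-O-TIPS group should shift the prenyl group to C8, free the 5-OH and close the chromene. Because a 4'-phenoxide opens the flavanone ring, both ethers are installed before the C2 stereocentre is set by an asymmetric conjugate addition.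

Key step: step 10

Remark: the target is read as (2S); a B-ring phenoxide at 4' or 2' can open the flavanone through a quinone methide and racemise C2, so no B-ring phenol is alkylated once C2 exists, the alkyne is capped with trimethylsilyl for the rhodium step, and only neutral or buffered conditions follow.
Remark: the (S)-biaryl bisphosphine is assumed to show on the chromone the facial sense it shows on cyclic enones (aryl to the Re face of C2, giving 2S); the antipodal ligand is used if a phenylboronic acid model shows the opposite sense.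
Remark: 1-(2,6-dihydroxy-4-methoxyphenyl)ethanone, 3-chloro-3-methylbut-1-yne and prenyl bromide are taken as purchasable.

Step 1
Reactants: 1 resorcinol; 2 3-chloro-3-methylbut-1-yne
Product: 3 3-(2-methylbut-3-yn-2-yloxy)phenol
Conditions: 1 (3 equiv), CuCl2·2H2O (1 mol%), DBU (1.2 equiv), MeCN, 0 °C
Reagents that add atoms: none
Why: Copper-catalysed propargylic etherification, in which DBU and the copper salt turn the tertiary propargylic chloride into a copper allenylidene-type electrophile that the phenol attacks at the tertiary carbon, while the excess of the symmetric diol holds the reaction at the mono-ether.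

Step 2
Reactants: 3 3-(2-methylbut-3-yn-2-yloxy)phenol
Product: 4 2-bromo-5-(2-methylbut-3-yn-2-yloxy)phenol
Conditions: NBS (1.0 equiv), i-Pr2NH (10 mol%), CH2Cl2, −20 to 0 °C
Reagents that add atoms: N-bromosuccinimide, O=C1CCC(=O)N1Br
Why: Amine-mediated ortho-selective electrophilic bromination of a phenol, in which the hydrogen-bonded N-bromoamine delivers bromine next to the hydroxyl group and, of the two ortho sites, the one para to the ether oxygen is more activated and free of the bulky tertiary ether, which also screens the position para to the hydroxyl.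

Step 3
Reactants: 4 2-bromo-5-(2-methylbut-3-yn-2-yloxy)phenol
Product: 5 [2-bromo-5-(2-methylbut-3-yn-2-yloxy)phenoxy]triisopropylsilane
Conditions: TIPSCl (1.2 equiv), imidazole (2.5 equiv), DMF, rt
Reagents that add atoms: chlorotri(propan-2-yl)silane, CC(C)[Si](Cl)(C(C)C)C(C)C
Why: Imidazole-promoted O-silylation of a phenol, which a single ortho bromine slows but does not prevent.

Step 4
Reactants: 5 [2-bromo-5-(2-methylbut-3-yn-2-yloxy)phenoxy]triisopropylsilane
Product: 6 [2-bromo-5-[2-methyl-4-(trimethylsilyl)but-3-yn-2-yloxy]phenoxy]triisopropylsilane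
Conditions: LiN(i-Pr)2 (1.1 equiv) added to 5 and TMSCl (1.3 equiv), THF, −78 °C
Reagents that add atoms: chlorotrimethylsilane, C[Si](C)(C)Cl
Why: Deprotonation of the terminal alkyne, far more acidic than any aryl C–H, and C-silylation of the acetylide with in situ trapping, which masks the alkyne against the aryllithium of step 5 and the rhodium catalyst of step 8.

Step 5
Reactants: 6 [2-bromo-5-[2-methyl-4-(trimethylsilyl)but-3-yn-2-yloxy]phenoxy]triisopropylsilane
Product: 7 [4-[2-methyl-4-(trimethylsilyl)but-3-yn-2-yloxy]-2-(triisopropylsilyloxy)phenyl]boronic acid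
Conditions: B(Oi-Pr)3 (1.5 equiv), n-BuLi (1.1 equiv), THF/toluene, −78 °C; then 1 M aq. HCl to pH 5, 0 °C
Reagents that add atoms: triisopropyl borate, CC(C)OB(OC(C)C)OC(C)C; water, O
Why: Bromine–lithium exchange with the borate already present, so that the ortho-silyloxy aryllithium is trapped before an anionic oxygen-to-carbon silyl shift can compete, followed by hydrolysis of the borate to the boronic acid.

Step 6
Reactants: 8 1-(2,6-dihydroxy-4-methoxyphenyl)ethanone; 9 1-bromo-3-methylbut-2-ene (prenyl bromide)
Product: 10 1-[2-hydroxy-4-methoxy-6-(3-methylbut-2-enyloxy)phenyl]ethanone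
Conditions: 9 (1.05 equiv), K2CO3 (1.1 equiv), acetone, 50 °C
Reagents that add atoms: none
Why: Williamson ether synthesis on one of two equivalent phenols, after which the remaining hydroxyl is locked in a hydrogen bond to the ketone and is alkylated much more slowly.

Step 7
Reactants: 10 1-[2-hydroxy-4-methoxy-6-(3-methylbut-2-enyloxy)phenyl]ethanone
Product: 12 7-methoxy-5-(3-methylbut-2-enyloxy)-4H-chromen-4-one, via enaminone 11 (not isolated)
Conditions: Me2NCH(OMe)2 (2 equiv), toluene, 95 °C; evaporate; AcOH, 70 °C
Reagents that add atoms: N,N-dimethylformamide dimethyl acetal, COC(OC)N(C)C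
Why: Enaminone formation at the acetyl methyl group followed by acid-promoted conjugate addition of the phenol and loss of dimethylamine, the usual enaminone route to 2,3-unsubstituted chromones, under acid mild enough to spare the prenyl ether.

Step 8
Reactants: 12 7-methoxy-5-(3-methylbut-2-enyloxy)-4H-chromen-4-one; 7 [4-[2-methyl-4-(trimethylsilyl)but-3-yn-2-yloxy]-2-(triisopropylsilyloxy)phenyl]boronic acid
Product: 13 (2S)-7-methoxy-5-(3-methylbut-2-enyloxy)-4'-[2-methyl-4-(trimethylsilyl)but-3-yn-2-yloxy]-2'-(triisopropylsilyloxy)flavanone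
Conditions: 7 (2.5 equiv), [Rh(OH)(cod)]2 (2.5 mol%), (S)-MeO-F12-BIPHEP [(S)-2,2'-bis[bis(3,4,5-trifluorophenyl)phosphino]-6,6'-dimethoxybiphenyl] (5.5 mol%), degassed toluene/H2O 10:1, 50 °C, no added base
Reagents that add atoms: none
Why: Rhodium-catalysed asymmetric conjugate addition of an arylboronic acid to a chromone (Hayashi–Miyaura reaction), in which the aryl group passes from boron to monovalent rhodium, inserts the C2=C3 bond and the rhodium enolate is protonated by water, the C2-symmetric electron-poor bisphosphine steering the aryl group to the Re face of C2 to set the (2S) centre, while the base-free medium leaves both silyl groups and the new flavanone untouched.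

Step 9
Reactants: 13 (2S)-7-methoxy-5-(3-methylbut-2-enyloxy)-4'-[2-methyl-4-(trimethylsilyl)but-3-yn-2-yloxy]-2'-(triisopropylsilyloxy)flavanone
Product: 14 (2S)-7-methoxy-5-(3-methylbut-2-enyloxy)-4'-(2-methylbut-3-yn-2-yloxy)-2'-(triisopropylsilyloxy)flavanone
Conditions: AgNO3 (0.2 equiv), acetone/H2O 10:1, rt, dark
Reagents that add atoms: none
Why: Silver-catalysed protodesilylation of a trimethylsilylalkyne through a silver acetylide, a neutral method that leaves the aryl silyl ether intact and creates no phenoxide that could open the flavanone ring.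

Step 10
Reactants: 14 (2S)-7-methoxy-5-(3-methylbut-2-enyloxy)-4'-(2-methylbut-3-yn-2-yloxy)-2'-(triisopropylsilyloxy)flavanone
Product: 21 (2S)-2'-O-(triisopropylsilyl)maackiaflavanone A, via C6 reverse-prenyl dienone 15 (not isolated), via C8 prenyl dienone 16 (not isolated), via 8-prenyl 5-phenol 17 (not isolated), via allenyl dienone 18 (not isolated), via allenyl phenol 19 (not isolated), via ortho-quinone methide 20 (not isolated)
Conditions: Eu(fod)3 (10 mol%; fod = 6,6,7,7,8,8,8-heptafluoro-2,2-dimethyloctane-3,5-dionate), PhCl, Ar, 85 °C until 14 is consumed; then 130 °C, sealed vessel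
Reagents that add atoms: none
Why: On ring A the trivalent europium centre, held between the C4 carbonyl and O5, promotes an aromatic Claisen shift of the prenyl group from O5 to C6 (15) and then a Cope shift on to C8 (16) before 15 can enolise, and tautomerisation gives the chelated 5-phenol 17. On ring B, at the higher temperature, the aryl propargyl ether undergoes a propargyl Claisen shift to C5' (18), enolisation to the allenyl phenol 19 and a 1,5-hydrogen shift to the ortho-quinone methide 20. The pyran ring closes from 20 by a thermal oxa-6π electrocyclisation that forms the O4'–CMe2 bond. Both halves are known separately, as the Lewis-acid-promoted para-Claisen–Cope shift of 5-O-prenyl flavonoids and the thermal conversion of aryl 1,1-dimethylpropargyl ethers into 2,2-dimethylchromenes, and they are combined here in one vessel by staging the temperature. The step is an isomerisation that creates no stereocentre, and C2 should keep its configuration because no base is present and the B-ring phenol appears only briefly and in neutral form. It needs C8 over C6 on ring A, which the chelated Lewis acid favours by speeding both sigmatropic shifts relative to enolisation, and C5' over C3' on ring B, which the bulky 2'-O-TIPS group and the para-directing effect of that oxygen should secure.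

Step 11
Reactants: 21 (2S)-2'-O-(triisopropylsilyl)maackiaflavanone A
Product: 22 maackiaflavanone A
Conditions: Bu4NF/AcOH (1:1.2, 1.5 equiv), THF, 0 °C
Reagents that add atoms: none
Why: Fluoride cleavage of the aryl silyl ether, buffered with acetic acid so that the 2'-oxygen is released as the neutral phenol and ring opening through an ortho-quinone methide, with loss of the C2 configuration, stays closed.

Compound list
1 | resorcinol | Oc1cccc(O)c1 | starting material
2 | 3-chloro-3-methylbut-1-yne | C#CC(C)(C)Cl | starting material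
3 | 3-(2-methylbut-3-yn-2-yloxy)phenol | C#CC(C)(C)Oc1cccc(O)c1 | intermediate
4 | 2-bromo-5-(2-methylbut-3-yn-2-yloxy)phenol | C#CC(C)(C)Oc1ccc(Br)c(O)c1 | intermediate
5 | [2-bromo-5-(2-methylbut-3-yn-2-yloxy)phenoxy]triisopropylsilane | C#CC(C)(C)Oc1ccc(Br)c(O[Si](C(C)C)(C(C)C)C(C)C)c1 | intermediate
6 | [2-bromo-5-[2-methyl-4-(trimethylsilyl)but-3-yn-2-yloxy]phenoxy]triisopropylsilane | C[Si](C)(C)C#CC(C)(C)Oc1ccc(Br)c(O[Si](C(C)C)(C(C)C)C(C)C)c1 | intermediate
7 | [4-[2-methyl-4-(trimethylsilyl)but-3-yn-2-yloxy]-2-(triisopropylsilyloxy)phenyl]boronic acid | C[Si](C)(C)C#CC(C)(C)Oc1ccc(B(O)O)c(O[Si](C(C)C)(C(C)C)C(C)C)c1 | intermediate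
8 | 1-(2,6-dihydroxy-4-methoxyphenyl)ethanone | CC(=O)c1c(O)cc(OC)cc1O | starting material
9 | 1-bromo-3-methylbut-2-ene (prenyl bromide) | CC(C)=CCBr | starting material
10 | 1-[2-hydroxy-4-methoxy-6-(3-methylbut-2-enyloxy)phenyl]ethanone | CC(=O)c1c(O)cc(OC)cc1OCC=C(C)C | intermediate
11 | (E)-3-(dimethylamino)-1-[2-hydroxy-4-methoxy-6-(3-methylbut-2-enyloxy)phenyl]prop-2-en-1-one | CN(C)/C=C/C(=O)c1c(O)cc(OC)cc1OCC=C(C)C | intermediate
12 | 7-methoxy-5-(3-methylbut-2-enyloxy)-4H-chromen-4-one | COc1cc(OCC=C(C)C)c2C(=O)C=COc2c1 | intermediate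
13 | (2S)-7-methoxy-5-(3-methylbut-2-enyloxy)-4'-[2-methyl-4-(trimethylsilyl)but-3-yn-2-yloxy]-2'-(triisopropylsilyloxy)flavanone | COc1cc(OCC=C(C)C)c2c(c1)O[C@H](c1ccc(OC(C)(C)C#C[Si](C)(C)C)cc1O[Si](C(C)C)(C(C)C)C(C)C)CC2=O | intermediate
14 | (2S)-7-methoxy-5-(3-methylbut-2-enyloxy)-4'-(2-methylbut-3-yn-2-yloxy)-2'-(triisopropylsilyloxy)flavanone (key-step precursor) | COc1cc(OCC=C(C)C)c2c(c1)O[C@H](c1ccc(OC(C)(C)C#C)cc1O[Si](C(C)C)(C(C)C)C(C)C)CC2=O | intermediate
15 | ring-A ortho-dienone: C5 ketone, C6 sp3 carrying H and a 2-methylbut-3-en-2-yl group, ring B as in 14 | COC1=CC2=C(C(=O)C[C@@H](c3ccc(OC(C)(C)C#C)cc3O[Si](C(C)C)(C(C)C)C(C)C)O2)C(=O)C1C(C)(C)C=C | intermediate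
16 | ring-A para-dienone: C5 ketone, C8 sp3 carrying H and a 3-methylbut-2-enyl group, ring B as in 14 | COC1=CC(=O)C2=C(C1CC=C(C)C)O[C@H](c1ccc(OC(C)(C)C#C)cc1O[Si](C(C)C)(C(C)C)C(C)C)CC2=O | intermediate
17 | (2S)-5-hydroxy-7-methoxy-8-(3-methylbut-2-enyl)-4'-(2-methylbut-3-yn-2-yloxy)-2'-(triisopropylsilyloxy)flavanone | COc1cc(O)c2c(c1CC=C(C)C)O[C@H](c1ccc(OC(C)(C)C#C)cc1O[Si](C(C)C)(C(C)C)C(C)C)CC2=O | intermediate
18 | ring-B dienone: C4' ketone, C5' sp3 carrying H and a 3-methylbuta-1,2-dienyl group, ring A as in 17 | COc1cc(O)c2c(c1CC=C(C)C)O[C@H](C1=CC(C=C=C(C)C)C(=O)C=C1O[Si](C(C)C)(C(C)C)C(C)C)CC2=O | intermediate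
19 | (2S)-5,4'-dihydroxy-7-methoxy-5'-(3-methylbuta-1,2-dienyl)-8-(3-methylbut-2-enyl)-2'-(triisopropylsilyloxy)flavanone | COc1cc(O)c2c(c1CC=C(C)C)O[C@H](c1cc(C=C=C(C)C)c(O)cc1O[Si](C(C)C)(C(C)C)C(C)C)CC2=O | intermediate
20 | ring-B ortho-quinone methide: C4' ketone, C5' exocyclic 3-methylbut-2-enylidene, ring A as in 17 | COc1cc(O)c2c(c1CC=C(C)C)O[C@H](C1=CC(=CC=C(C)C)C(=O)C=C1O[Si](C(C)C)(C(C)C)C(C)C)CC2=O | intermediate
21 | (2S)-2'-O-(triisopropylsilyl)maackiaflavanone A | COc1cc(O)c2c(c1CC=C(C)C)O[C@H](c1cc3c(cc1O[Si](C(C)C)(C(C)C)C(C)C)OC(C)(C)C=C3)CC2=O | intermediate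
22 | maackiaflavanone A, (2S) | COc1cc(O)c2c(c1CC=C(C)C)O[C@H](c1cc3c(cc1O)OC(C)(C)C=C3)CC2=O | target

Total step count: 11.
Longest linear sequence: 9 steps (steps 1 to 5 and 8 to 11, from resorcinol).

Steps most likely to fail

Step 10. What may go wrong: the C6 dienone may enolise before the Cope shift, leaving the reverse-prenyl group at C6; the propargyl unit may migrate in part to C3'; and the hotter second stage may erode the C2 configuration through reversible ring opening. Fallback: the two rearrangements are separated and the pyran is made before the stereocentre exists. The fallback sets out from 5, which on heating in N,N-diethylaniline at 180 °C should undergo the propargyl Claisen and electrocyclisation sequence to 6-bromo-2,2-dimethyl-7-(triisopropylsilyloxy)-2H-chromene F1, any regioisomer being removed at this achiral stage. Bromine–lithium exchange with in situ borate trapping, as in step 5, then gives the chromenylboronic acid F2. The rhodium-catalysed conjugate addition of step 8 to chromone 12 should give the (2S)-5-O-prenyl flavanone with the finished pyran F3. The Eu(fod)3-promoted Claisen–Cope shift alone, at 85 °C, comes back to the route at 21.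

Step 8. What may go wrong: transmetalation and insertion of the ortho-silyloxy aryl group may be slow, so that protodeboronation wins, or the faces of the electron-rich chromone may be poorly discriminated. Fallback: the C2–O1 bond is made last and the enantiomers are separated. The fallback sets out from 6, which by bromine–lithium exchange (n-BuLi, −78 °C) and quenching with DMF gives the aldehyde F4. Aldol addition of the dilithio derivative of 10 (LiN(i-Pr)2, 2.2 equiv, THF, −78 °C) to F4 gives the racemic β-hydroxy ketone F5. Intramolecular Mitsunobu etherification (PPh3, DIAD, THF, 0 °C) closes the pyranone ring to the racemic flavanone F6. Preparative HPLC on a chiral stationary phase delivers the (2S) enantiomer, which is 13, where the route resumes.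

Step 5. What may go wrong: the silyl group may migrate from oxygen to carbon in the aryllithium, and the electron-rich boronic acid may lose boron during acidic work-up. Fallback: boron is introduced without an aryllithium. The fallback sets out from 6, which under Miyaura borylation (bis(pinacolato)diboron, Pd(dppf)Cl2, KOAc, dioxane, 85 °C) gives the pinacol boronate F7. Oxidative cleavage of the pinacol unit (NaIO4, NH4OAc, acetone/H2O, rt) comes back to the route at 7.

Further compounds
F1 | step 10 | 6-bromo-2,2-dimethyl-7-(triisopropylsilyloxy)-2H-chromene | CC1(C)C=Cc2cc(Br)c(O[Si](C(C)C)(C(C)C)C(C)C)cc2O1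
F2 | step 10 | [2,2-dimethyl-7-(triisopropylsilyloxy)-2H-chromen-6-yl]boronic acid | CC1(C)C=Cc2cc(B(O)O)c(O[Si](C(C)C)(C(C)C)C(C)C)cc2O1
F3 | step 10 | (2S)-7-methoxy-5-(3-methylbut-2-enyloxy)-2'-(triisopropylsilyloxy)flavanone with a 2,2-dimethylpyran fused at O4' and C5' | COc1cc(OCC=C(C)C)c2c(c1)O[C@H](c1cc3c(cc1O[Si](C(C)C)(C(C)C)C(C)C)OC(C)(C)C=C3)CC2=O
F4 | step 8 | 4-[2-methyl-4-(trimethylsilyl)but-3-yn-2-yloxy]-2-(triisopropylsilyloxy)benzaldehyde | C[Si](C)(C)C#CC(C)(C)Oc1ccc(C=O)c(O[Si](C(C)C)(C(C)C)C(C)C)c1
F5 | step 8 | racemic 3-hydroxy-1-[2-hydroxy-4-methoxy-6-(3-methylbut-2-enyloxy)phenyl]-3-[4-[2-methyl-4-(trimethylsilyl)but-3-yn-2-yloxy]-2-(triisopropylsilyloxy)phenyl]propan-1-one | COc1cc(O)c(C(=O)CC(O)c2ccc(OC(C)(C)C#C[Si](C)(C)C)cc2O[Si](C(C)C)(C(C)C)C(C)C)c(OCC=C(C)C)c1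
F6 | step 8 | racemic form of 13 | COc1cc(OCC=C(C)C)c2c(c1)OC(c1ccc(OC(C)(C)C#C[Si](C)(C)C)cc1O[Si](C(C)C)(C(C)C)C(C)C)CC2=O
F7 | step 5 | pinacol ester of boronic acid 7 | C[Si](C)(C)C#CC(C)(C)Oc1ccc(B2OC(C)(C)C(C)(C)O2)c(O[Si](C(C)C)(C(C)C)C(C)C)c1
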